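**Retrosynthetic overview**

1. Target ⇐ acid hydrolysis of the trans-(9R,10S)-9,10-epoxy-11-ol, with water attacking C9 with inversion; the C11 tertiary alcohol is already in place.
2. Epoxy alcohol ⇐ hydroxyl-directed, metal-free peptide-peracid asymmetric epoxidation of the (9E)-allylic tertiary alcohol (new step; sets C9 and C10).
3. That aryl ether ⇐ Mitsunobu coupling of 5,7-dihydroxycoumarin (7-OH) with the (2E,6E,9E)-triene-1,11-diol.
4. Trienediol ⇐ C8–C9 allyl–alkenyl Suzuki coupling of (E)-8-bromogeranyl acetate (from geranyl acetate by SeO2 oxidation and Appel bromination) with an (E)-alkenylboronate carrying the CMe2OH end.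
5. Rings: both coumarin rings are bought intact in 5,7-dihydroxycoumarin; the only ring made is the oxirane (step 5), opened again in step 6.

Assumption: side-chain carbons are numbered as in farnesol (C1 = OCH2 … C11 = CMe2OH), and geranyl acetate, the alkenylboronate and 5,7-dihydroxycoumarin are taken as catalogue compounds.

**Route**

Step 1
Reactants: 1 geranyl acetate
Product: 2 (2E,6E)-8-hydroxy-3,7-dimethylocta-2,6-dien-1-yl acetate
Conditions: SeO2 (0.1 equiv), t-BuOOH (70% aq., 3 equiv), salicylic acid (0.1 equiv), CH2Cl2, rt, 24 h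
Reagents that add atoms: tert-butyl hydroperoxide, CC(C)(C)OO; selenium dioxide, O=[Se]=O (catalytic oxygen carrier)
Why: SeO2/t-BuOOH allylic oxidation (ene reaction then [2,3]-sigmatropic shift) hydroxylates only the (E)-methyl of the electron-rich 6,7-alkene, the 2,3-alkene being deactivated by the allylic acetate, and no stereocentre is formed.

Step 2
Reactants: 2 (2E,6E)-8-hydroxy-3,7-dimethylocta-2,6-dien-1-yl acetate
Product: 3 (2E,6E)-8-bromo-3,7-dimethylocta-2,6-dien-1-yl acetate
Conditions: CBr4 (1.2 equiv), PPh3 (1.2 equiv), CH2Cl2, 0 °C, 1 h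
Reagents that add atoms: carbon tetrabromide, BrC(Br)(Br)Br
Why: Appel bromination converts the primary allylic alcohol into the bromide under neutral conditions without allylic transposition or loss of the acetate, and no stereocentre is formed.

Step 3
Reactants: 3 (2E,6E)-8-bromo-3,7-dimethylocta-2,6-dien-1-yl acetate; 4 (E)-2-methyl-4-(4,4,5,5-tetramethyl-1,3,2-dioxaborolan-2-yl)but-3-en-2-ol
Product: 6 (2E,6E,9E)-3,7,11-trimethyldodeca-2,6,9-triene-1,11-diol, via trienyl acetate 5 (not isolated)
Conditions: Pd(PPh3)4 (3 mol%), K2CO3 (3 equiv), THF/H2O (5:1), 45 °C, 4 h; then MeOH, rt, 2 h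
Reagents that add atoms: none
Why: Suzuki–Miyaura allyl–alkenyl coupling, in which zerovalent palladium adds to the allylic bromide far faster than to the trisubstituted allylic acetate and the alkenyl group is delivered to the less hindered CH2 terminus with retention of all (E) geometries, is followed by carbonate-mediated methanolysis of the acetate; no stereocentre is formed.

Step 4
Reactants: 6 (2E,6E,9E)-3,7,11-trimethyldodeca-2,6,9-triene-1,11-diol; 7 5,7-dihydroxycoumarin (1.5 equiv)
Product: 8 5-hydroxy-7-{[(2E,6E,9E)-11-hydroxy-3,7,11-trimethyldodeca-2,6,9-trien-1-yl]oxy}coumarin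
Conditions: PPh3 (1.3 equiv), DIAD (1.3 equiv), THF, 0 °C → rt
Reagents that add atoms: none
Why: Mitsunobu etherification activates only the primary allylic alcohol (the tertiary one is inert) and alkylates the more acidic, less hindered 7-OH of 7 in preference to the peri 5-OH; no stereocentre is formed.

Step 5
Reactants: 8 5-hydroxy-7-{[(2E,6E,9E)-11-hydroxy-3,7,11-trimethyldodeca-2,6,9-trien-1-yl]oxy}coumarin
Product: 9 5-hydroxy-7-{[(2E,6E)-8-[(2R,3S)-3-(2-hydroxypropan-2-yl)oxiran-2-yl]-3,7-dimethylocta-2,6-dien-1-yl]oxy}coumarin, the (9R,10S)-9,10-epoxide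
Conditions: Boc-Asp-Pro-Aib-Phe-OMe (10 mol%, Pro opposite in configuration to Asp and Phe; peptide enantiomer giving (9R,10S)-9), DMAP (10 mol%), DIC (2 equiv), 30% aq. H2O2 (2.5 equiv), CHCl3, 4 °C, 24–36 h
Reagents that add atoms: hydrogen peroxide, OO
Why: Proposed new method: the Asp side-chain acid of a β-turn peptide is cycled to its peracid by DIC/H2O2 (DMAP as acyl-transfer co-catalyst) while the peptide backbone hydrogen-bonds the tertiary C11–OH, so oxygen is delivered in a Henbest-type butterfly transition state to one face of the adjacent (E)-9,10-alkene, overriding the higher innate nucleophilicity of the remote 6,7-alkene (the 2,3-alkene and the coumarin C3=C4 are electron-poor) and setting C9 and C10 together as the (9R,10S)-trans-epoxide; the sense of induction cannot be predicted, so the first run fixes which antipode is used (both mirror-image peptides are equally accessible); the closest known reaction type is the aspartyl-peptide-catalysed, hydroxyl-directed site- and enantioselective epoxidation of primary allylic alcohols such as the 2,3-alkene of farnesol, not yet shown for tertiary allylic alcohols bearing a trans-disubstituted alkene.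

Step 6
Reactants: 9 the (9R,10S)-9,10-epoxide
Product: 10 5-hydroxy-7-{[(2E,6E,9S,10S)-9,10,11-trihydroxy-3,7,11-trimethyldodeca-2,6-dien-1-yl]oxy}coumarin (CNP0174708.2)
Conditions: HClO4 (0.3 M), THF/H2O (3:1), 0 °C → rt, 6–12 h
Reagents that add atoms: water, O
Why: Acid-catalysed anti (SN2-like) epoxide hydrolysis, in which water attacks C9 rather than the neopentyl-like, inductively deactivated C10 next to the quaternary carbinol, inverts C9 and retains C10, turning the (9R,10S)-trans-epoxide into the (9S,10S)-anti-diol beside the existing C11 alcohol.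

**Compound list**

1 | geranyl acetate, (2E)-3,7-dimethylocta-2,6-dien-1-yl acetate | C/C(=C\COC(C)=O)CCC=C(C)C | starting material
2 | (2E,6E)-8-hydroxy-3,7-dimethylocta-2,6-dien-1-yl acetate | C/C(=C\COC(C)=O)CC/C=C(\C)CO | intermediate
3 | (2E,6E)-8-bromo-3,7-dimethylocta-2,6-dien-1-yl acetate | C/C(=C\COC(C)=O)CC/C=C(\C)CBr | intermediate
4 | (E)-2-methyl-4-(4,4,5,5-tetramethyl-1,3,2-dioxaborolan-2-yl)but-3-en-2-ol | CC(C)(O)/C=C/B1OC(C)(C)C(C)(C)O1 | starting material
5 | (2E,6E,9E)-11-hydroxy-3,7,11-trimethyldodeca-2,6,9-trien-1-yl acetate | C/C(=C\COC(C)=O)CC/C=C(\C)C/C=C/C(C)(C)O | intermediate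
6 | (2E,6E,9E)-3,7,11-trimethyldodeca-2,6,9-triene-1,11-diol | C/C(=C\CO)CC/C=C(\C)C/C=C/C(C)(C)O | intermediate
7 | 5,7-dihydroxycoumarin (5,7-dihydroxy-2H-chromen-2-one) | O=c1ccc2c(O)cc(O)cc2o1 | starting material
8 | 5-hydroxy-7-{[(2E,6E,9E)-11-hydroxy-3,7,11-trimethyldodeca-2,6,9-trien-1-yl]oxy}coumarin | C/C(=C\COc1cc(O)c2ccc(=O)oc2c1)CC/C=C(\C)C/C=C/C(C)(C)O | intermediate
9 | 5-hydroxy-7-{[(2E,6E)-8-[(2R,3S)-3-(2-hydroxypropan-2-yl)oxiran-2-yl]-3,7-dimethylocta-2,6-dien-1-yl]oxy}coumarin | C/C(=C\COc1cc(O)c2ccc(=O)oc2c1)CC/C=C(\C)C[C@H]1O[C@@H]1C(C)(C)O | intermediate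
10 | 5-hydroxy-7-{[(2E,6E,9S,10S)-9,10,11-trihydroxy-3,7,11-trimethyldodeca-2,6-dien-1-yl]oxy}coumarin | C/C(=C\COc1cc(O)c2ccc(=O)oc2c1)CC/C=C(\C)C[C@H](O)[C@H](O)C(C)(C)O | target

**Step count and risks**

Total steps: 6. Longest linear sequence: 6 (1 → 2 → 3 → 6 → 8 → 9 → 10).

The three steps most likely to fail:

First, step 5, the proposed peptide-peracid epoxidation. The 6,7-trisubstituted alkene is innately more nucleophilic than the target 9,10-alkene, the free 5-OH may compete for the catalyst's hydrogen-bond sites, and the facial sense is not predictable in advance. Running to partial conversion and recycling 8 is the first remedy. The fallback sets out from 8 and comes back to the route at 9. It uses the known alkoxide-templated asymmetric epoxidation of tertiary allylic alcohols: Hf(OtBu)4 (tetravalent hafnium) with a chiral C2-symmetric bishydroxamic acid ligand and cumene hydroperoxide in toluene. Here the substrate is bound covalently as its alkoxide to the metal peroxide, so site selectivity no longer depends on hydrogen bonding, and the ligand antipode is chosen to give the (9R,10S)-epoxide. No new compound arises on this way (none F0).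

Second, step 4, the Mitsunobu coupling. Some 5-O-alkylation or bis-alkylation of 7 is possible. The fallback sets out from 7 and comes back at 8, fixing regiochemistry by protection. Ac2O/pyridine gives 5,7-diacetoxycoumarin F1. PhSH/imidazole in NMP at 0 °C removes the more labile, less hindered 7-acetate, as known for peracetylated 5,7-dihydroxychromenones, to give 5-acetoxy-7-hydroxycoumarin F2. Mitsunobu coupling with 6 (PPh3, DIAD, THF) gives 5-acetoxy-7-{[(2E,6E,9E)-11-hydroxy-3,7,11-trimethyldodeca-2,6,9-trien-1-yl]oxy}coumarin F3. K2CO3/MeOH at 0 °C then releases 8.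

Third, step 6, the epoxide hydrolysis. Any attack of water at C10 gives the enantiomer of 10 and erodes ee. The acid may also touch the allylic aryl ether or trigger a semipinacol shift of the tertiary carbinol. The fallback sets out from 9 and comes back at 10. Ti(OiPr)4 and PhCO2H in CH2Cl2 at rt open the epoxide of the chelated 2,3-epoxy alcohol at the distal carbon C9 with inversion, giving 5-hydroxy-7-{[(2E,6E,9S,10S)-9-benzoyloxy-10,11-dihydroxy-3,7,11-trimethyldodeca-2,6-dien-1-yl]oxy}coumarin F4. K2CO3/MeOH then removes the benzoate to give 10.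

**Further compounds**

F0 | step 5 | none | none
F1 | step 4 | 5,7-diacetoxycoumarin | O=c1ccc2c(OC(C)=O)cc(OC(C)=O)cc2o1
F2 | step 4 | 5-acetoxy-7-hydroxycoumarin | O=c1ccc2c(OC(C)=O)cc(O)cc2o1
F3 | step 4 | 5-acetoxy-7-{[(2E,6E,9E)-11-hydroxy-3,7,11-trimethyldodeca-2,6,9-trien-1-yl]oxy}coumarin | C/C(=C\COc1cc(OC(C)=O)c2ccc(=O)oc2c1)CC/C=C(\C)C/C=C/C(C)(C)O
F4 | step 6 | 5-hydroxy-7-{[(2E,6E,9S,10S)-9-benzoyloxy-10,11-dihydroxy-3,7,11-trimethyldodeca-2,6-dien-1-yl]oxy}coumarin | C/C(=C\COc1cc(O)c2ccc(=O)oc2c1)CC/C=C(\C)C[C@H](OC(=O)c1ccccc1)[C@H](O)C(C)(C)O
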